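**Plan**

- Retrosynthesis: cut O1–C2 of ring C first (the C8a hydroxyl adds to an ynone), then C5–C6 and C4a–C8a of ring A (Diels–Alder reaction and aromatisation), then the bond from C8 to the butenolide α-carbon (Stille) and the carbonyl–ethynyl bond of the dienophile (Grignard).
- Feature used: ring A (C4a, C5, C6, C7, C8, C8a; flavone numbering) carries oxygen on C7 and C8a, the butenolide on C8 between them and the acyl carbon C4 on C4a. This 2-acylresorcinol monoether is the imprint of a 1,1,3-trioxygenated butadiene with the butenolide on its C2, combined with an acetylenic ketone.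
- Forward: the butenolide ring is made first (hydrostannation–lactonisation), coupled to iodinated methyl 3-methoxybut-2-enoate, then dienolised and silylated. Ring A forms by cycloaddition to 1-phenylpenta-1,4-diyn-3-one, and ring C closes last in the 6-endo-dig mode.
- Stereochemistry: the target has no stereocentre. The alkene geometries and the one transient ketal centre on the way are erased when ring A becomes aromatic.

Key step: step 8

Assumption: compounds 9, 10, 11 and 12 are drawn as single alkene isomers; these geometries disappear on aromatisation, so any isomer mixture serves.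

**Route**

Step 1
Reactants: 1 methyl propiolate; 2 acetone
Product: 4 methyl 4-hydroxy-4-methylpent-2-ynoate, via lithium methyl propiolate 3 (not isolated)
Conditions: n-BuLi (1.0 equiv), THF, −78 °C; acetone, −78 °C; AcOH quench at −78 °C
Reagents that add atoms: none
Why: Acetylide addition to a ketone; the lithiated propiolate is stable at −78 °C, adds 1,2 to acetone, and the cold acidic quench prevents the alkoxide from reverting or attacking the ester.

Step 2
Reactants: 4 methyl 4-hydroxy-4-methylpent-2-ynoate
Product: 6 5,5-dimethyl-3-(tributylstannyl)furan-2(5H)-one, via methyl (E)-4-hydroxy-4-methyl-2-(tributylstannyl)pent-2-enoate 5 (not isolated)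
Conditions: Bu3SnH (1.1 equiv), Pd(PPh3)4 (2 mol %), THF, 0 °C to rt; then PPTS (cat.), PhMe, 60 °C
Reagents that add atoms: tributyltin hydride, CCCC[SnH](CCCC)CCCC
Why: Palladium-catalysed hydrostannation of a 2-alkynoate adds H and Sn syn with tin on the α-carbon (ester polarisation and the bulky carbinol both direct it there), which puts the ester cis to the tertiary alcohol so that lactonisation to the α-stannyl butenolide follows.

Step 3
Reactants: 7 methyl (E)-3-methoxybut-2-enoate
Product: 9 methyl (Z)-2-iodo-3-methoxybut-2-enoate, via methyl 3-acetoxy-2-iodo-3-methoxybutanoate 8 (not isolated)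
Conditions: NIS (1.2 equiv), AcOH (2 equiv), CH2Cl2, rt, dark; then Et3N (3 equiv), 0 °C to rt
Reagents that add atoms: N-iodosuccinimide, O=C1CCC(=O)N1I
Why: Electrophilic iodoacetoxylation of the enol ether double bond puts iodine on the nucleophilic α-carbon, and triethylamine then removes the acidic α-proton with loss of acetate (addition–elimination), the known way to α-iodo-β-methoxy acrylates.

Step 4
Reactants: 6 5,5-dimethyl-3-(tributylstannyl)furan-2(5H)-one; 9 methyl (Z)-2-iodo-3-methoxybut-2-enoate
Product: 10 methyl (E)-2-(5,5-dimethyl-2-oxo-2,5-dihydrofuran-3-yl)-3-methoxybut-2-enoate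
Conditions: Pd(PPh3)4 (5 mol %), CuI (10 mol %), CsF (2 equiv), DMF, 45 °C
Reagents that add atoms: none
Why: Stille coupling with CuI/CsF activation, a combination suited to hindered and electron-poor alkenylstannanes, should join the butenolide α-carbon to C2 of the iodo enoate with retention at both alkenes.

Step 5
Reactants: 10 methyl (E)-2-(5,5-dimethyl-2-oxo-2,5-dihydrofuran-3-yl)-3-methoxybut-2-enoate
Product: 12 3-[(1Z)-1,3-dimethoxy-1-(trimethylsilyloxy)buta-1,3-dien-2-yl]-5,5-dimethylfuran-2(5H)-one, via lithium dienolate 11 (not isolated)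
Conditions: LDA (1.1 equiv), THF, −78 °C; TMSCl (1.3 equiv), −78 to 0 °C; volatiles including i-Pr2NH removed in vacuo, pentane, filtration under argon; used crude
Reagents that add atoms: chlorotrimethylsilane, C[Si](C)(C)Cl
Why: Dienolisation and O-silylation of a vinylogous ester, the standard preparation of Brassard-type dienes; the γ-methyl cis to the ester is the only acidic C–H (the butenolide has no α- or γ-hydrogen), and the amine is stripped off because it would add to the ynone of step 8.

Step 6
Reactants: 13 3-phenylprop-2-ynal; 14 ethynylmagnesium bromide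
Product: 15 1-phenylpenta-1,4-diyn-3-ol (racemic)
Conditions: THF, 0 °C; then 1 M HCl, 0 °C
Reagents that add atoms: none
Why: Grignard 1,2-addition of the ethynyl anion to the unhindered ynal carbonyl gives the bis-propargylic alcohol, whose carbinol centre is removed by the next oxidation.

Step 7
Reactants: 15 1-phenylpenta-1,4-diyn-3-ol
Product: 16 1-phenylpenta-1,4-diyn-3-one
Conditions: Dess–Martin periodinane (1.2 equiv), CH2Cl2, 0 °C to rt; short silica plug; used at once
Reagents that add atoms: none
Why: Dess–Martin oxidation converts the activated bis-propargylic alcohol to the cross-conjugated diynone under neutral, non-nucleophilic conditions that the sensitive terminal ynone should tolerate.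

Step 8
Reactants: 12 3-[(1Z)-1,3-dimethoxy-1-(trimethylsilyloxy)buta-1,3-dien-2-yl]-5,5-dimethylfuran-2(5H)-one (1.5 equiv); 16 1-phenylpenta-1,4-diyn-3-one
Product: 19 1-[3-(5,5-dimethyl-2-oxo-2,5-dihydrofuran-3-yl)-2-hydroxy-4-methoxyphenyl]-3-phenylprop-2-yn-1-one, via cyclohexadiene cycloadduct 17 (not isolated), via aryl trimethylsilyl ether 18 (not isolated)
Conditions: PhMe, −20 °C to rt; then TFA (5 mol %), CH2Cl2, 0 °C; H2O work-up
Reagents that add atoms: none
Why: This is a Diels–Alder reaction of a 1,1,3-trioxygenated ketene acetal diene with an acetylenic ketone followed by aromatisation, the known entry to acylresorcinol ethers: the CH2 carbon of the diene (C4), where the three oxygens concentrate the HOMO, attacks the unsubstituted CH end of the ynone to make C5–C6, and the ketene acetal carbon (C1) then closes onto the carbon next to the carbonyl to make C4a–C8a. Ring A is thus closed as a six-membered ring in a (4+2) mode that is concerted but asynchronous or, at the limit, a Mukaiyama–Michael addition followed by ring closure. Anhydrous acid then ionises the C–OMe bond of the mixed ketal in 17 to a silyloxy-arenium ion that loses the C6 proton (net 1,4-elimination of methanol, done before water is added so that the C7 enol ether is not hydrolysed), and the aryl silyl ether 18 is hydrolysed on work-up to the phenol, which is hydrogen-bonded to the ynone carbonyl. The only new stereocentre, the ketal carbon of 17, is formed racemic and is erased on aromatisation. The step needs the terminal alkyne to react in preference to the phenyl-capped one and with the right orientation; the open CH terminus of that alkyne and the polarisation of the ketene acetal should secure both. The butenolide alkene should not act as a diene terminus because its β-carbon is electron-poor and sits next to the quaternary C5.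

Step 9
Reactants: 19 1-[3-(5,5-dimethyl-2-oxo-2,5-dihydrofuran-3-yl)-2-hydroxy-4-methoxyphenyl]-3-phenylprop-2-yn-1-one
Product: 20 8-(5,5-dimethyl-2-oxo-2,5-dihydrofuran-3-yl)-7-methoxy-2-phenyl-4H-chromen-4-one
Conditions: DMAP (20 mol %), DMF, 0 °C to rt
Reagents that add atoms: none
Why: Nucleophile-catalysed intramolecular oxa-Michael cyclisation; DMAP adds reversibly to the ynone β-carbon and the C8a phenol displaces it at that same carbon, so ring C can only close in the 6-endo-dig mode and the 5-exo aurone is avoided.

**Compound list**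

1 | methyl propiolate | C#CC(=O)OC | starting material
2 | acetone | CC(C)=O | starting material
3 | lithium methyl propiolate (methyl 3-lithioprop-2-ynoate) | [Li]C#CC(=O)OC | intermediate
4 | methyl 4-hydroxy-4-methylpent-2-ynoate | COC(=O)C#CC(C)(C)O | intermediate
5 | methyl (E)-4-hydroxy-4-methyl-2-(tributylstannyl)pent-2-enoate | CCCC[Sn](CCCC)(CCCC)/C(C(=O)OC)=C/C(C)(C)O | intermediate
6 | 5,5-dimethyl-3-(tributylstannyl)furan-2(5H)-one | CCCC[Sn](CCCC)(CCCC)C1=CC(C)(C)OC1=O | intermediate
7 | methyl (E)-3-methoxybut-2-enoate | CO/C(C)=C/C(=O)OC | starting material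
8 | methyl 3-acetoxy-2-iodo-3-methoxybutanoate (diastereomer mixture) | COC(=O)C(I)C(C)(OC)OC(C)=O | intermediate
9 | methyl (Z)-2-iodo-3-methoxybut-2-enoate | CO/C(C)=C(\I)C(=O)OC | intermediate
10 | methyl (E)-2-(5,5-dimethyl-2-oxo-2,5-dihydrofuran-3-yl)-3-methoxybut-2-enoate | CO/C(C)=C(\C1=CC(C)(C)OC1=O)C(=O)OC | intermediate
11 | lithium (1E)-2-(5,5-dimethyl-2-oxo-2,5-dihydrofuran-3-yl)-1,3-dimethoxybuta-1,3-dien-1-olate | CO/C(O[Li])=C(/C(OC)=C)C1=CC(C)(C)OC1=O | intermediate
12 | 3-[(1Z)-1,3-dimethoxy-1-(trimethylsilyloxy)buta-1,3-dien-2-yl]-5,5-dimethylfuran-2(5H)-one | CO/C(O[Si](C)(C)C)=C(/C(OC)=C)C1=CC(C)(C)OC1=O | intermediate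
13 | 3-phenylprop-2-ynal | O=CC#Cc1ccccc1 | starting material
14 | ethynylmagnesium bromide | C#C[Mg]Br | starting material
15 | 1-phenylpenta-1,4-diyn-3-ol (racemic) | C#CC(O)C#Cc1ccccc1 | intermediate
16 | 1-phenylpenta-1,4-diyn-3-one | C#CC(=O)C#Cc1ccccc1 | intermediate
17 | 1-[5-(5,5-dimethyl-2-oxo-2,5-dihydrofuran-3-yl)-4,6-dimethoxy-6-(trimethylsilyloxy)cyclohexa-1,4-dien-1-yl]-3-phenylprop-2-yn-1-one (racemic) | COC1=C(C2=CC(C)(C)OC2=O)C(OC)(O[Si](C)(C)C)C(C(=O)C#Cc2ccccc2)=CC1 | intermediate
18 | 1-[3-(5,5-dimethyl-2-oxo-2,5-dihydrofuran-3-yl)-4-methoxy-2-(trimethylsilyloxy)phenyl]-3-phenylprop-2-yn-1-one | COc1ccc(C(=O)C#Cc2ccccc2)c(O[Si](C)(C)C)c1C1=CC(C)(C)OC1=O | intermediate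
19 | 1-[3-(5,5-dimethyl-2-oxo-2,5-dihydrofuran-3-yl)-2-hydroxy-4-methoxyphenyl]-3-phenylprop-2-yn-1-one | COc1ccc(C(=O)C#Cc2ccccc2)c(O)c1C1=CC(C)(C)OC1=O | intermediate
20 | 8-(5,5-dimethyl-2-oxo-2,5-dihydrofuran-3-yl)-7-methoxy-2-phenyl-4H-chromen-4-one | COc1ccc2c(=O)cc(-c3ccccc3)oc2c1C1=CC(C)(C)OC1=O | target

**Count**

Total steps: 9. Longest linear sequence: 6 steps (steps 1, 2, 4, 5, 8, 9, from methyl propiolate). The iodide (step 3) and the diynone (steps 6, 7) are side branches.

**Steps most likely to fail, with fallbacks**

Step 8. The doubly activated terminal diynone may oligomerise, may take the diene at its phenyl-capped triple bond, or may stop after conjugate addition because the butenolide on the diene C2 crowds the acetal carbon. The fallback sets out from diene 12 and keeps the same two ring-A bonds but uses commercial but-3-yn-2-one, a well-behaved dienophile for oxygenated dienes. In toluene this should give the cycloadduct 1-[5-(5,5-dimethyl-2-oxo-2,5-dihydrofuran-3-yl)-4,6-dimethoxy-6-(trimethylsilyloxy)cyclohexa-1,4-dien-1-yl]ethan-1-one F1 and, after acid-induced loss of methanol, the aryl silyl ether 1-[3-(5,5-dimethyl-2-oxo-2,5-dihydrofuran-3-yl)-4-methoxy-2-(trimethylsilyloxy)phenyl]ethan-1-one F2; neither would be isolated. Aqueous work-up should then give the acetophenone 1-[3-(5,5-dimethyl-2-oxo-2,5-dihydrofuran-3-yl)-2-hydroxy-4-methoxyphenyl]ethan-1-one F3. Ring C is then built in the Baker–Venkataraman manner: F3 is treated with LiN(SiMe3)2 (3 equiv, THF, −78 °C) and benzoyl chloride to give, by C-acylation of the ketone enolate, the diketone 1-[3-(5,5-dimethyl-2-oxo-2,5-dihydrofuran-3-yl)-2-hydroxy-4-methoxyphenyl]-3-phenylpropane-1,3-dione F4. Cyclodehydration (p-TsOH cat., PhMe, 80 °C) comes back to the route at 20.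

Step 4. Transmetalation from the electron-poor α-stannyl lactone to a crowded, tetrasubstituted alkenylpalladium iodide may be so slow that protodestannylation and homocoupling consume both partners. The fallback reverses the polarity and changes the metal (Negishi coupling); it sets out from 6 and 9. Iododestannylation of 6 (I2, CH2Cl2, 0 °C) should give 3-iodo-5,5-dimethylfuran-2(5H)-one F5. Zinc insertion into 9 (Zn dust, LiCl, THF, rt) should give iodo[(2Z)-1,3-dimethoxy-1-oxobut-2-en-2-yl]zinc F6, in which zinc and the β-methoxy group are cis and so poorly disposed to elimination. Coupling of F5 with F6 (Pd(OAc)2 2 mol %, SPhos 4 mol %, THF, rt to 50 °C) comes back to the route at 10.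

Step 5. The lithium amide may attack the lactone, or the extended enolate, whose charge reaches C4 of the butenolide, may be silylated on carbon, so that no usable diene is obtained. In that case ring A is taken ready-made and only the C8–butenolide bond is formed; the fallback sets out from stannane 6 and commercial 7-hydroxy-2-phenyl-4H-chromen-4-one. Iodination of the latter (NIS, DMF, rt) at C8, the more nucleophilic ortho position of 7-hydroxychromones, should give 7-hydroxy-8-iodo-2-phenyl-4H-chromen-4-one F7. O-Methylation (MeI, K2CO3, acetone, 50 °C) should give 8-iodo-7-methoxy-2-phenyl-4H-chromen-4-one F8. Stille coupling of F8 with 6 (Pd(PPh3)4, CuI, CsF, DMF, 60 °C), a partner class established for 3-stannylbutenolides, comes back to the route at 20.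

**Further compounds**

F1 | step 8 | 1-[5-(5,5-dimethyl-2-oxo-2,5-dihydrofuran-3-yl)-4,6-dimethoxy-6-(trimethylsilyloxy)cyclohexa-1,4-dien-1-yl]ethan-1-one | COC1=C(C2=CC(C)(C)OC2=O)C(OC)(O[Si](C)(C)C)C(C(C)=O)=CC1
F2 | step 8 | 1-[3-(5,5-dimethyl-2-oxo-2,5-dihydrofuran-3-yl)-4-methoxy-2-(trimethylsilyloxy)phenyl]ethan-1-one | COc1ccc(C(C)=O)c(O[Si](C)(C)C)c1C1=CC(C)(C)OC1=O
F3 | step 8 | 1-[3-(5,5-dimethyl-2-oxo-2,5-dihydrofuran-3-yl)-2-hydroxy-4-methoxyphenyl]ethan-1-one | COc1ccc(C(C)=O)c(O)c1C1=CC(C)(C)OC1=O
F4 | step 8 | 1-[3-(5,5-dimethyl-2-oxo-2,5-dihydrofuran-3-yl)-2-hydroxy-4-methoxyphenyl]-3-phenylpropane-1,3-dione | COc1ccc(C(=O)CC(=O)c2ccccc2)c(O)c1C1=CC(C)(C)OC1=O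
F5 | step 4 | 3-iodo-5,5-dimethylfuran-2(5H)-one | CC1(C)C=C(I)C(=O)O1
F6 | step 4 | iodo[(2Z)-1,3-dimethoxy-1-oxobut-2-en-2-yl]zinc | CO/C(C)=C(\[Zn]I)C(=O)OC
F7 | step 5 | 7-hydroxy-8-iodo-2-phenyl-4H-chromen-4-one | O=c1cc(-c2ccccc2)oc2c(I)c(O)ccc12
F8 | step 5 | 8-iodo-7-methoxy-2-phenyl-4H-chromen-4-one | COc1ccc2c(=O)cc(-c3ccccc3)oc2c1I
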